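## Structural features

Dichrostachine N is a trans-fused decalin (rings A and B; C1–C10, with C17 on C8, C18/C19 on C4 and C20 on C10) linked through the C11 methylene to a cis-fused bicycle. That bicycle is cyclohexene ring C (C12, C13=C14, C15, C6′, C1′) fused to ring D, a 4′-methoxycyclohex-3′-ene-2′,5′-dione, and quaternary C1′ also bears a 5-hydroxy-7-methoxychromon-2-yl group. The decalin has four stereocentres: the 2α carbinol, C5 and quaternary C10 (trans fusion, 10β-methyl), and the tertiary 9α carbinol, which lies between C10 and the C8 exocyclic methylene and is β to the C7 ketone. Rings C and D carry the contiguous triad C12/C1′/C6′, with C11 cis to the chromone and trans to both ring D carbons; an endo Diels–Alder addition of an (E)-diene to the corresponding quinone would not give this relationship. The fragile groups are the β-hydroxy-α-methylene ketone (Michael acceptor, retro-aldol), the methoxy-ene-dione with its epimerisable C6′–H (reducible, base-labile), and the chromone with its chelated phenol. The real difficulty is threefold: the C9–C11 bond between two crowded halves, the 9α-hydroxyl beside an exocyclic methylene, and absolute control of the C12/C1′/C6′ triad, which is remote from the decalin centres. Ring A (C1–C5, C10) has its only functional group, the C2 carbinol, between the C1 and C3 methylenes and is framed by quaternary C10 and C4; the key step therefore forms C2=C3 by metathesis of a C10 allyl group with a C4 vinyl group on a preformed ring B, and that alkene is the handle for the 2α-hydroxyl.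

## Logic of the disconnections

**38 ⇒ 37 ⇒ 36.** No skeletal bond is cut. The C5′ ketone, the 5-hydroxyl and the 2α-hydroxyl of 38 are traced to the ketal, the aryl acetal and the silyl ether of 37, and the C7 ketone of 37 to the allylic alcohol of 36. The ene-dione and the methylene ketone are the least robust groups and so appear last; every earlier intermediate then has a ring D without enolisable hydrogen. The demand is that the final step be acidic and never basic.

**36 ⇒ 35 ⇒ 34.** The C9–O bond and the C8=C17 alkene are traced to an 8α,9α-epoxide in 35 and to the tetrasubstituted C8=C9 alkene of 34. The 7α-hydroxyl can deliver oxygen only to the α face of that alkene, and a base-induced opening towards the C17 methyl keeps the C9–O bond. C9 is thus set relative to a centre that comes from the chiral pool. The demand is that the isomerisation take a methyl hydrogen and not one from C11.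

**33 ⇒ 19 + 31.** The C9–C11 bond is cut between an sp2 and a primary sp3 carbon. This is the most convergent cut, and each half brings its own stereocentres. The demand is a cross-coupling at a tetrasubstituted C9–OTf centre flanked by quaternary C10, with an organometal mild enough for a ketone, a ketal and a chromone; hence the alkylzinc 32.

**19 ⇒ 11.** The C8–C17 bond, the C2–O bond and the C9–OTf bond are removed. All three are operations around the ketone and the alkene that the ring closure leaves behind. The only enolate of the C9 ketone is β to the C7 oxygen, so the methylation is run on the alkoxide (12, 13), the triflate is made without an enolate, and the hydroboration waits until the ketone is masked as the triflate.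

**11 ⇒ 10 (key step).** The C2=C3 bond is cut, opening ring A to a C10 allyl and a C4 vinyl group. Both arms can be put on ring B by one conjugate addition–alkylation pair, and the alkene is the later handle for C2–OH. The demand is only that the two arms be trans on ring B.

**10 ⇒ 7 ⇒ 5 + 6 + 8.** The C10–C1 bond (allylation) and the C5–C4 bond (conjugate addition at the γ-carbon of 6) are cut. The quaternary C4 and C10 and the trans C5/C10 relationship then arise from two anti additions steered by the C7 oxygen. The demand is that the enolate formed in the conjugate addition be kept regiodefined, which is why the adduct is held as silyl enol ether 7.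

**5 ⇒ 1.** The isopropenyl C–C bond is exchanged for C–O with retention. This gives the C7 oxygen, later the directing group for C9, from the chiral pool in three steps.

**31 ⇒ 30 ⇒ 29 ⇒ 25 + 27.** The C11–I bond is traced to C11–OH. The chromone is cut at C2–C3 (condensation) and O1–C2 (cyclodehydration). The carbon that becomes chromone C2 is the ester carbonyl of the tether in 25, so one condensation both builds the heterocycle and frees C11–OH. The demand is addition to a carbonyl on quaternary C1′. Because 25 is racemic, the sulfonate that activates C11 is made from an enantiopure sulfonyl chloride and the diastereomers are separated.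

**25 ⇒ 24 ⇒ 23 ⇒ 21 + 22.** The C12–C1′ and C15–C6′ bonds are cut (intramolecular Diels–Alder), then the ester C–O bond, and ring D is traced to the aromatic ring of 22 by dearomatisation. The three-atom ester tether and the (Z)-diene force C11 and the tether carbonyl cis, which is the relationship that an intermolecular endo addition cannot give. The demand is a dienophile reactive enough for an ester-tethered (Z)-diene.

**21 ⇒ 20 and 27 ⇒ 26.** A semihydrogenation and a mono-protection.

## Other disconnections considered

**Alternative 1:** The cut is C12–C1′, with the C14–O bond sacrificed. Ring C would come from an Ireland–Claisen ring contraction of the six-membered lactone A2, whose silyl ketene acetal rearranges through a boat transition state to the ring C acid A1.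
- In its favour: the C12/C1′ pair, including the quaternary carbon, would be set by suprafacial chirality transfer from the C14 carbinol and the (Z)-alkene, so the absolute configuration of the triad could stem from one asymmetric reduction. The chromone is in place from the start.
- Against it here: A2 needs a long linear preparation; the enolisation must be done beside a chromone with a free chelated phenol; A1 still lacks C3′ and C4′, so ring D has to be annulated afterwards.
- Comparison: both plans use a pericyclic step with a geometrically enforced transition state (boat Claisen there, tether-enforced cycloaddition in step 14). On enantiocontrol the alternative is the better one, because the chosen plan resolves racemic 29 and discards half of it. On step economy the chosen plan is better, since step 14 forms both ring C bonds, all three stereocentres and the masked ring D from a two-step precursor. The alternative does not address the decalin; it would replace steps 12–18 only.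

**Alternative 2:** The cuts are C4–C5 and C9–C10. Both carbocycles of the decalin would form at once from the acyclic polyene A4 by a hydrogen-atom-transfer radical bicyclisation (Fe(acac)3, PhSiH3) to the decalin A3.
- In its favour: two rings, two C–C bonds and the C5, C10, C8 and C9 centres in one operation, with the 8-methyl group and C11 already present. On ring-forming economy this is the better plan, and it is at least the equal of the chosen route in functional-group tolerance.
- Against it here: the only stereocentre of A4 is C2, and 1,3-induction in a radical cascade is a weaker control element than the chiral-pool-directed anti additions of steps 4 and 5. The hydrogen atom must select the 1,1-disubstituted alkene over the trisubstituted alkene and the enone. A3 has hydrogen at C9, so the 9α-hydroxyl and the C8 methylene would still need an oxidation sequence, and the bond from C11 to ring C would have to be made at the stereogenic secondary carbon C12.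
- Comparison: the alternative reaches a more advanced decalin in fewer steps. The chosen plan is longer (eleven steps to 19), but each centre has its own independent control element, and the union with ring C is an sp2–sp3 coupling and not a substitution at C12.

**Alternative 3:** The cuts are C2′–C3′ and C4′–C5′. Ring D would be closed last by adding the sulfonyl-stabilised anion of γ-lactone A6 (LiOtBu) to the vinyl sulfone A7, followed by Dieckmann closure and two sulfinate eliminations, to the protected target A5.
- In its favour: the reducible ene-dione would never face organometallic steps, and the reagent fixes the position of the methoxy group. On regiochemical certainty this equals the chosen plan, where the methoxy group comes from 22.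
- Against it here: the anion at C2′ is neopentyl and must add intermolecularly; alkoxide acts next to C6′–H once the dione forms, so the cis fusion is at risk; the base must coexist with the chromone and a free tertiary C9–OH; A6 must itself be assembled on ring C.
- Comparison: the alternative is better in that no ketal has to survive eight steps. The chosen plan is better in step count (ring D from an aromatic acid in step 14) and in that ring D meets only acid at the end.

Key step: step 6

Assumptions: atom numbers are those of the target, and α is the face opposite the C10 methyl group. Compounds 20, 22 and 26 are taken as purchasable. Compounds 25, 28 and 29 are racemic and drawn as the enantiomer that is carried on. The descriptors of 10 and 11 were checked against 38 and against 1: C7 of the decalin is C5 of 1 and the Criegee step retains its configuration, so 1 is the correct antipode and the structures need no change. The design is changed at three places: the conjugate adduct is kept as silyl enol ether 7 so that its enolate stays regiodefined; the C8 methylation is run on the free alkoxide and the triflate is made without an enolate, because every enolate of the C9 ketone is β to the C7 oxygen; and the hydroboration is placed after the triflation so that no borane meets the ketone.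

## Route

Step 1
Reactants: 1 (R)-carvone
Product: 3 (R)-5-acetoxy-2-methylcyclohex-2-en-1-one, via methoxy hydroperoxide 2 (not isolated)
Conditions: O3, CH2Cl2–MeOH, −78 °C; then Ac2O, Et3N, DMAP (cat.), −78 °C → rt
Reagents that add atoms: ozone O=[O+][O-]; methanol CO (in 2 only); acetic anhydride CC(=O)OC(C)=O
Why: Ozone cleaves only the electron-rich isopropenyl group (the enone alkene is deactivated) and methanol traps the carbonyl oxide; the peracetate of 2 undergoes Criegee rearrangement in which the ring carbon migrates to oxygen with retention, so the future C7 centre is carried over from 1 unchanged.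

Step 2
Reactants: 3 (R)-5-acetoxy-2-methylcyclohex-2-en-1-one
Product: 4 (R)-5-hydroxy-2-methylcyclohex-2-en-1-one
Conditions: K2CO3, MeOH, 0 °C
Reagents that add atoms: none
Why: Transesterification at 0 °C should remove the acetate faster than the β-acyloxy ketone can eliminate.

Step 3
Reactants: 4 (R)-5-hydroxy-2-methylcyclohex-2-en-1-one
Product: 5 (R)-5-(tert-butyldimethylsilyloxy)-2-methylcyclohex-2-en-1-one
Conditions: TBSCl, imidazole, DMF, rt
Reagents that add atoms: tert-butyldimethylsilyl chloride CC(C)(C)[Si](C)(C)Cl
Why: Standard silylation; the ether masks the alcohol for the Lewis-acid and organolithium steps.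

Step 4
Reactants: 5 (R)-5-(tert-butyldimethylsilyloxy)-2-methylcyclohex-2-en-1-one; 6 prenyltrimethylsilane
Product: 7 trimethylsilyl enol ether of 3,5-trans-5-(tert-butyldimethylsilyloxy)-2-methyl-3-(2-methylbut-3-en-2-yl)cyclohexanone
Conditions: Tf2NH (5 mol %), CH2Cl2, −78 °C; Et3N quench, non-aqueous work-up
Reagents that add atoms: none
Why: Hosomi–Sakurai conjugate addition catalysed by Me3SiNTf2 (formed from Tf2NH and 6): the silane reacts at its γ-carbon, making C4 quaternary, on the enone face anti to the silyloxy group (axial attack, 3,5-trans), which sets C5. The silyl group ends on oxygen, so the regiodefined C9=C10 enol ether survives, which a TiCl4 work-up would not allow.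

Step 5
Reactants: 7 trimethylsilyl enol ether; 8 allyl bromide
Product: 10 2-allyl-5-(tert-butyldimethylsilyloxy)-2-methyl-3-(2-methylbut-3-en-2-yl)cyclohexanone (10α-allyl, 10β-methyl, 5α-H, 7α-OTBS), via lithium enolate 9 (not isolated)
Conditions: MeLi, THF, 0 °C; then DMPU, allyl bromide, −78 → 0 °C
Reagents that add atoms: none
Why: MeLi cleaves the O–Si bond to the regiospecific lithium enolate, which allyl bromide C-alkylates anti to the neighbouring tert-alkyl group (pseudoaxial to avoid strain with the C10 methyl); this sets quaternary C10 with the two alkenyl arms trans. This enolate points away from C7, so no β-elimination is possible.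

Step 6
Reactants: 10 key-step precursor (ring B ketone with C10 allyl and C5 1,1-dimethylallyl groups)
Product: 11 7α-(tert-butyldimethylsilyloxy)-4,4,10β-trimethyl-5α-octal-2-en-9-one (trans-fused)
Conditions: RuCl2(=CHPh)(H2IMes)(PCy3) (second-generation Grubbs catalyst, 5 mol %), CH2Cl2 (0.005 M), 40 °C
Reagents that add atoms: none
Why: Ring-closing olefin metathesis by the Chauvin mechanism: after loss of PCy3 the ruthenium alkylidene exchanges with the unhindered allyl group, placing the metal on C2, and this alkylidene adds to the neopentyl vinyl group to give a ruthenacyclobutane whose cycloreversion forms C2=C3 and releases Ru=CH2; ethylene loss drives the sequence. The closest known reaction type is diene metathesis to cyclohexenes that carry allylic quaternary carbons. Ring A closes as a six-membered carbocycle by joining the ends of two arms on adjacent ring B carbons, and the new alkene is necessarily cis within the ring. No stereocentre is created; the trans ring fusion follows from the anti arrangement of the arms fixed in steps 4 and 5, which lets both sit equatorial on ring B. The step needs chemoselectivity for the two monosubstituted alkenes over the ketone and the silyl ether, which this catalyst provides. It also needs ring closure to outrun intermolecular metathesis, which dilution and the two quaternary centres that hold the chain ends together should secure. Alkene migration from the vinyl side is blocked by quaternary C4.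

Step 7
Reactants: 11 7α-(tert-butyldimethylsilyloxy)-4,4,10β-trimethyl-5α-octal-2-en-9-one
Product: 12 7α-hydroxy-4,4,10β-trimethyl-5α-octal-2-en-9-one
Conditions: HF (48 % aq.), MeCN, 0 °C → rt
Reagents that add atoms: none
Why: Acidic desilylation; a basic fluoride source could open the β-hydroxy ketone by retro-aldol and scramble C7.

Step 8
Reactants: 12 7α-hydroxy-4,4,10β-trimethyl-5α-octal-2-en-9-one
Product: 15 4,4,8,10β-tetramethyl-7α-(triethylsilyloxy)-5α-octal-2-en-9-one (C8 epimers), via dilithium alkoxide enolate 13 (not isolated), via lithium alkoxide 14 (not isolated)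
Conditions: LiN(iPr)2 (2.1 equiv), THF, −78 → −40 °C; MeI, DMPU, −78 → −30 °C; then Et3SiCl, Et3N, 0 °C
Reagents that add atoms: iodomethane CI; chlorotriethylsilane CC[Si](Cl)(CC)CC
Why: Fráter–Seebach-type alkylation of the β-hydroxy ketone dianion: the ketone can enolise only towards C8, and with the C7 oxygen as an alkoxide (no leaving group) C-methylation should replace the E1cB elimination expected of a β-silyloxy enolate. The alkoxide is silylated in the same flask; the C8 configuration is irrelevant because C8 becomes trigonal in step 9.

Step 9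
Reactants: 15 4,4,8,10β-tetramethyl-7α-(triethylsilyloxy)-5α-octal-2-en-9-one
Product: 16 4,4,8,10β-tetramethyl-7α-(triethylsilyloxy)-5α-octa-2,8-dien-9-yl trifluoromethanesulfonate
Conditions: Tf2O, 2,6-di-tert-butyl-4-methylpyridine, CH2Cl2, 0 °C → rt
Reagents that add atoms: trifluoromethanesulfonic anhydride O=S(=O)(OS(=O)(=O)C(F)(F)F)C(F)(F)F
Why: O-Triflation of the ketone followed by loss of the only α-hydrogen (C8–H) to the hindered base gives the tetrasubstituted enol triflate without an enolate β to the silyloxy group.

Step 10
Reactants: 16 dienyl triflate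
Product: 18 2α-hydroxy-4,4,8,10β-tetramethyl-7α-(triethylsilyloxy)-5α-octal-8-en-9-yl trifluoromethanesulfonate, via alkylborane 17 (not isolated)
Conditions: 9-BBN, THF, 0 → 50 °C; then NaBO3·4H2O, THF–H2O, rt
Reagents that add atoms: 9-borabicyclo[3.3.1]nonane B1C2CCCC1CCC2 (in 17); sodium perborate [Na+].[O-]OB=O
Why: Hydroboration–oxidation: the electron-poor tetrasubstituted enol triflate is inert, boron goes to C2 because C3 is neopentyl, and it adds from the α face because the β face is screened by the axial 4β- and 10β-methyl groups. Oxidation with retention then gives the equatorial 2α-alcohol and sets C2.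

Step 11
Reactants: 18 2α-hydroxy triflate
Product: 19 2α-(tert-butyldimethylsilyloxy)-4,4,8,10β-tetramethyl-7α-(triethylsilyloxy)-5α-octal-8-en-9-yl trifluoromethanesulfonate (fragment 1)
Conditions: TBSCl, imidazole, DMF, rt
Reagents that add atoms: tert-butyldimethylsilyl chloride CC(C)(C)[Si](C)(C)Cl
Why: Silylation of the unhindered equatorial alcohol; the two silyl ethers differ in lability so that C7–O can be freed alone in step 20.

Step 12
Reactants: 20 (Z)-3-methylpent-2-en-4-yn-1-ol
Product: 21 (Z)-3-methylpenta-2,4-dien-1-ol
Conditions: H2 (1 atm), Pd/CaCO3 poisoned with Pb(OAc)2 (Lindlar catalyst), quinoline, EtOAc, 0 °C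
Reagents that add atoms: none
Why: Lindlar semihydrogenation stops the terminal alkyne at the alkene and leaves the trisubstituted (Z)-alkene untouched.

Step 13
Reactants: 21 (Z)-3-methylpenta-2,4-dien-1-ol; 22 2-hydroxy-4,5-dimethoxybenzoic acid
Product: 23 (Z)-3-methylpenta-2,4-dienyl 2-hydroxy-4,5-dimethoxybenzoate
Conditions: PPh3, DIAD, THF, 0 °C → rt
Reagents that add atoms: none
Why: Mitsunobu esterification: the carboxylate, far more acidic than the chelated phenol, displaces the activated primary allylic alcohol by SN2 without touching the diene geometry.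

Step 14
Reactants: 23 (Z)-3-methylpenta-2,4-dienyl 2-hydroxy-4,5-dimethoxybenzoate
Product: 25 racemic tricyclic lactone (cis-fused γ-lactone C11–O–CO–C1′; ring C with C13=C14; ring D with C2′ ketone, 4′-methoxy C3′=C4′ enol ether and C5′ dimethyl ketal; C11 cis to the lactone carbonyl, C2′ and C5′ cis), via quinone monoketal 24 (not isolated)
Conditions: PhI(OAc)2, MeOH, 0 °C; solvent exchange; toluene (0.01 M), BHT, 100 °C
Reagents that add atoms: methanol CO
Why: Oxidative dearomatisation para to the 5′-methoxy group gives the quinone monoketal, whose ester-bearing C1′=C6′ bond (activated by ketone and ester) undergoes an intramolecular Diels–Alder reaction with the tethered diene. The three-atom tether and the (Z)-diene permit only the cis-fused lactone with the ketal ring endo, which fixes C12, C1′ and C6′ in the relative configuration of the target (racemic).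

Step 15
Reactants: 26 2,6-dihydroxy-4-methoxyacetophenone
Product: 27 2-hydroxy-4-methoxy-6-(methoxymethoxy)acetophenone
Conditions: MOMCl (1.05 equiv), iPr2NEt, CH2Cl2, 0 °C
Reagents that add atoms: chloromethyl methyl ether COCCl
Why: The two phenols are equivalent, and after the first alkylation the remaining one is deactivated by its hydrogen bond to the ketone.

Step 16
Reactants: 25 racemic tricyclic lactone; 27 2-hydroxy-4-methoxy-6-(methoxymethoxy)acetophenone
Product: 29 racemic chromone alcohol (5-MOM-protected chromone on C1′, C11 hydroxymethyl on C12, ring D masked as in 25), via β-diketone 28 (not isolated)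
Conditions: 27 (2 equiv), LiN(SiMe3)2 (4.4 equiv), THF, −78 → 0 °C; 25, −78 °C → rt; AcOH; then PPTS, 4 Å MS, toluene, 80 °C
Reagents that add atoms: none
Why: Claisen condensation: the dianion of 27 attacks the lactone carbonyl (C2′ is a hindered vinylogous ester and ring D has no enolisable hydrogen), which opens the lactone to the β-diketone and frees C11–OH. Anhydrous acid then closes the phenol onto the C1′-bound carbonyl and dehydrates to the aromatic pyranone while the MOM ether and the ketal are kept.

Step 17
Reactants: 29 racemic chromone alcohol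
Product: 30 (1S)-camphor-10-sulfonate of the enantiomer of 29 with the target configuration at C12, C1′ and C6′
Conditions: (1S)-10-camphorsulfonyl chloride, Et3N, DMAP (cat.), CH2Cl2, 0 °C; diastereomers separated (chromatography, crystallisation)
Reagents that add atoms: (1S)-10-camphorsulfonyl chloride CC1(C)[C@@H]2CC[C@@]1(CS(=O)(=O)Cl)C(=O)C2
Why: Sulfonylation of the primary alcohol with an enantiopure sulfonyl chloride turns the racemate into two separable diastereomers, which fixes the absolute configuration of the triad by resolution; the same sulfonate is the leaving group for step 18. The configuration of 30 would be assigned by crystallography.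

Step 18
Reactants: 30 camphorsulfonate
Product: 31 C11 iodide (fragment 2)
Conditions: NaI, butan-2-one, 60 °C
Reagents that add atoms: sodium iodide [Na+].[I-]
Why: Finkelstein substitution at the β-branched primary carbon; no stereocentre is involved.

Step 19
Reactants: 31 C11 iodide (fragment 2); 19 enol triflate (fragment 1)
Product: 33 coupling product (C9–C11 bond; C8=C9 tetrasubstituted alkene; 2α-OTBS, 7α-OTES; masked ring D; 5-O-MOM), via alkylzinc iodide 32 (not isolated)
Conditions: Zn dust (activated with BrCH2CH2Br and Me3SiCl), LiCl, THF, 40 °C; then 19, PdCl2(dppf) (5 mol %), THF–NMP, 55 °C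
Reagents that add atoms: zinc [Zn] (in 32)
Why: Zinc inserts into the C–I bond and tolerates the ketone, ketal and chromone. Negishi coupling follows: zerovalent palladium adds into the C9–OTf bond, and after transmetalation the wide-bite-angle ligand favours reductive elimination over β-hydride loss. sp2–sp3 couplings of 2,6,6-trisubstituted cyclohexenyl triflates are a known class.

Step 20
Reactants: 33 coupling product
Product: 34 7α-alcohol (2α-OTBS kept)
Conditions: HF·pyridine, pyridine, THF, 0 °C
Reagents that add atoms: none
Why: Buffered fluoride cleaves the more labile allylic triethylsilyl ether and should leave the TBS ether, the aryl MOM ether and the ketal.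

Step 21
Reactants: 34 7α-alcohol
Product: 35 8α,9α-epoxy-7α-alcohol
Conditions: VO(acac)2 (10 mol %), t-BuOOH (decane), CH2Cl2, 0 °C → rt
Reagents that add atoms: tert-butyl hydroperoxide CC(C)(C)OO
Why: Hydroxyl-directed epoxidation: the pseudoaxial 7α-hydroxyl binds the vanadium peroxide and delivers oxygen to the α face of the C8=C9 alkene, which is also the face away from the 10β-methyl; this sets C9. The ring C alkene and the enol ether have no directing group and should not react.

Step 22
Reactants: 35 8α,9α-epoxy-7α-alcohol
Product: 36 7α,9α-diol with C8=C17 exocyclic alkene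
Conditions: Et2Al(TMP) (from LiTMP and Et2AlCl, 5 equiv), toluene, 0 °C → rt; aq. potassium sodium tartrate
Reagents that add atoms: none
Why: Aluminium-amide isomerisation of an epoxide to an allylic alcohol: aluminium binds the epoxide oxygen and the amide removes a syn β-hydrogen through a cyclic transition state. The C17 methyl hydrogens are the most accessible (C7–H is anti to the epoxide oxygen, C11–H2 is crowded), so the C8–O bond breaks and the C9–O bond keeps its α configuration.

Step 23
Reactants: 36 7α,9α-diol
Product: 37 7-ketone (β-hydroxy-α-methylene ketone; 2α-OTBS, 5-O-MOM and C5′ ketal kept)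
Conditions: Dess–Martin periodinane, NaHCO3, CH2Cl2, 0 °C → rt
Reagents that add atoms: none
Why: The allylic C7 carbinol is the only secondary alcohol; the tertiary C9 alcohol cannot be oxidised.

Step 24
Reactants: 37 7-ketone
Product: 38 dichrostachine N
Conditions: HCl (2 M aq.), THF, 0 °C → rt
Reagents that add atoms: water O
Why: Aqueous acid hydrolyses the C5′ dimethyl ketal to the ketone and cleaves the aryl MOM ether and the secondary TBS ether. C8 has no hydrogen, so the β-hydroxy ketone cannot dehydrate through its enol, and C6′ is never exposed to base, so the cis fusion is kept.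

## Compound list

1 | (R)-carvone | CC1=CC[C@H](CC1=O)C(C)=C | starting material
2 | 5-(1-hydroperoxy-1-methoxyethyl)-2-methylcyclohex-2-en-1-one, ring centre as in 1 (not isolated) | CC1=CC[C@H](CC1=O)C(C)(OC)OO | intermediate
3 | (R)-5-acetoxy-2-methylcyclohex-2-en-1-one | CC1=CC[C@H](CC1=O)OC(C)=O | intermediate
4 | (R)-5-hydroxy-2-methylcyclohex-2-en-1-one | CC1=CC[C@H](CC1=O)O | intermediate
5 | (R)-5-(tert-butyldimethylsilyloxy)-2-methylcyclohex-2-en-1-one | CC1=CC[C@H](CC1=O)O[Si](C)(C)C(C)(C)C | intermediate
6 | prenyltrimethylsilane | CC(C)=CC[Si](C)(C)C | starting material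
7 | 5-(tert-butyldimethylsilyloxy)-2-methyl-3-(2-methylbut-3-en-2-yl)-1-(trimethylsilyloxy)cyclohex-1-ene, 3,5-trans | C1[C@H](O[Si](C)(C)C(C)(C)C)C[C@@H](C(C)(C)C=C)C(C)=C1O[Si](C)(C)C | intermediate
8 | allyl bromide | C=CCBr | starting material
9 | lithium enolate corresponding to 7 (not isolated) | C1[C@H](O[Si](C)(C)C(C)(C)C)C[C@@H](C(C)(C)C=C)C(C)=C1[O-].[Li+] | intermediate
10 | 2-allyl-5-(tert-butyldimethylsilyloxy)-2-methyl-3-(2-methylbut-3-en-2-yl)cyclohexanone; allyl trans to the 3-substituent, 3-substituent trans to the 5-silyloxy group | C1[C@H](O[Si](C)(C)C(C)(C)C)C[C@@H](C(C)(C)C=C)[C@](C)(CC=C)C1=O | intermediate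
11 | 7α-(tert-butyldimethylsilyloxy)-4,4,10β-trimethyl-5α-octal-2-en-9-one | C1[C@H](O[Si](C)(C)C(C)(C)C)C[C@H]2C(C)(C)C=CC[C@]2(C)C1=O | intermediate
12 | 7α-hydroxy-4,4,10β-trimethyl-5α-octal-2-en-9-one | C1[C@H](O)C[C@H]2C(C)(C)C=CC[C@]2(C)C1=O | intermediate
13 | dilithium 7α-alkoxide C8=C9 enolate of 12 (not isolated) | [Li+].[Li+].[O-]C1=C[C@H]([O-])C[C@H]2C(C)(C)C=CC[C@]12C | intermediate
14 | lithium 7α-alkoxide of 4,4,8,10β-tetramethyl-5α-octal-2-en-9-one, C8 epimers (not isolated) | CC1[C@H]([O-])C[C@H]2C(C)(C)C=CC[C@]2(C)C1=O.[Li+] | intermediate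
15 | 4,4,8,10β-tetramethyl-7α-(triethylsilyloxy)-5α-octal-2-en-9-one, C8 epimers | CC1[C@H](O[Si](CC)(CC)CC)C[C@H]2C(C)(C)C=CC[C@]2(C)C1=O | intermediate
16 | 4,4,8,10β-tetramethyl-7α-(triethylsilyloxy)-5α-octa-2,8-dien-9-yl trifluoromethanesulfonate | CC1=C(OS(=O)(=O)C(F)(F)F)[C@@]2(C)CC=CC(C)(C)[C@@H]2C[C@H]1O[Si](CC)(CC)CC | intermediate
17 | 2α-(9-borabicyclo[3.3.1]non-9-yl) adduct of 16 (not isolated) | CC1=C(OS(=O)(=O)C(F)(F)F)[C@@]2(C)C[C@@H](B3C4CCCC3CCC4)CC(C)(C)[C@@H]2C[C@H]1O[Si](CC)(CC)CC | intermediate
18 | 2α-hydroxy-4,4,8,10β-tetramethyl-7α-(triethylsilyloxy)-5α-octal-8-en-9-yl trifluoromethanesulfonate | CC1=C(OS(=O)(=O)C(F)(F)F)[C@@]2(C)C[C@@H](O)CC(C)(C)[C@@H]2C[C@H]1O[Si](CC)(CC)CC | intermediate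
19 | 2α-(tert-butyldimethylsilyloxy)-4,4,8,10β-tetramethyl-7α-(triethylsilyloxy)-5α-octal-8-en-9-yl trifluoromethanesulfonate (fragment 1) | CC1=C(OS(=O)(=O)C(F)(F)F)[C@@]2(C)C[C@@H](O[Si](C)(C)C(C)(C)C)CC(C)(C)[C@@H]2C[C@H]1O[Si](CC)(CC)CC | intermediate
20 | (Z)-3-methylpent-2-en-4-yn-1-ol | C#C/C(C)=C\CO | starting material
21 | (Z)-3-methylpenta-2,4-dien-1-ol | C=C/C(C)=C\CO | intermediate
22 | 2-hydroxy-4,5-dimethoxybenzoic acid | COc1cc(O)c(C(=O)O)cc1OC | starting material
23 | (Z)-3-methylpenta-2,4-dienyl 2-hydroxy-4,5-dimethoxybenzoate | C=C/C(C)=C\COC(=O)c1cc(OC)c(OC)cc1O | intermediate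
24 | (Z)-3-methylpenta-2,4-dienyl 3,3,4-trimethoxy-6-oxocyclohexa-1,4-diene-1-carboxylate (not isolated) | C=C/C(C)=C\COC(=O)C1=CC(OC)(OC)C(OC)=CC1=O | intermediate
25 | tricyclic lactone: γ-lactone C11–O–CO–C1′ cis-fused to ring C (13-methyl, C13=C14), ring D with C2′ ketone, 4′-methoxy C3′=C4′ and C5′ dimethyl ketal, rings C/D cis-fused (racemic; carried-on enantiomer drawn) | O=C1OC[C@@H]2C(C)=CC[C@H]3C(OC)(OC)C(OC)=CC(=O)[C@@]123 | intermediate
26 | 2,6-dihydroxy-4-methoxyacetophenone | CC(=O)c1c(O)cc(OC)cc1O | starting material
27 | 2-hydroxy-4-methoxy-6-(methoxymethoxy)acetophenone | CC(=O)c1c(O)cc(OC)cc1OCOC | intermediate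
28 | β-diketone: C1′-bound 3-[2-hydroxy-4-methoxy-6-(methoxymethoxy)phenyl]-3-oxopropanoyl group, C11 hydroxymethyl on C12, ring D as in 25 (racemic; not isolated) | OC[C@@H]1C(C)=CC[C@H]2C(OC)(OC)C(OC)=CC(=O)[C@@]12C(=O)CC(=O)c1c(O)cc(OC)cc1OCOC | intermediate
29 | chromone alcohol: 7-methoxy-5-(methoxymethoxy)chromon-2-yl on C1′, C11 hydroxymethyl on C12 cis to the chromone, ring D as in 25 (racemic; carried-on enantiomer drawn) | OC[C@@H]1C(C)=CC[C@H]2C(OC)(OC)C(OC)=CC(=O)[C@@]12c1cc(=O)c2c(OCOC)cc(OC)cc2o1 | intermediate
30 | (1S)-camphor-10-sulfonate of the drawn enantiomer of 29 | CC1(C)[C@@H]2CC[C@@]1(CS(=O)(=O)OC[C@@H]3C(C)=CC[C@H]4C(OC)(OC)C(OC)=CC(=O)[C@@]34c3cc(=O)c4c(OCOC)cc(OC)cc4o3)C(=O)C2 | intermediate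
31 | C11 iodide of the ring C/D chromone unit (fragment 2) | IC[C@@H]1C(C)=CC[C@H]2C(OC)(OC)C(OC)=CC(=O)[C@@]12c1cc(=O)c2c(OCOC)cc(OC)cc2o1 | intermediate
32 | C11 alkylzinc iodide from 31 (not isolated) | I[Zn]C[C@@H]1C(C)=CC[C@H]2C(OC)(OC)C(OC)=CC(=O)[C@@]12c1cc(=O)c2c(OCOC)cc(OC)cc2o1 | intermediate
33 | coupling product: C9–C11 bond, C8=C9 alkene with 8-methyl, 2α-OTBS, 7α-OTES, ring D ketal, 5-O-MOM | CC1=C(C[C@@H]3C(C)=CC[C@H]4C(OC)(OC)C(OC)=CC(=O)[C@@]34c3cc(=O)c4c(OCOC)cc(OC)cc4o3)[C@@]2(C)C[C@@H](O[Si](C)(C)C(C)(C)C)CC(C)(C)[C@@H]2C[C@H]1O[Si](CC)(CC)CC | intermediate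
34 | 7α-alcohol of 33 | CC1=C(C[C@@H]3C(C)=CC[C@H]4C(OC)(OC)C(OC)=CC(=O)[C@@]34c3cc(=O)c4c(OCOC)cc(OC)cc4o3)[C@@]2(C)C[C@@H](O[Si](C)(C)C(C)(C)C)CC(C)(C)[C@@H]2C[C@H]1O | intermediate
35 | 8α,9α-epoxy-7α-alcohol | C[C@@]12[C@H](O)C[C@H]3C(C)(C)C[C@H](O[Si](C)(C)C(C)(C)C)C[C@]3(C)[C@]1(C[C@@H]4C(C)=CC[C@H]5C(OC)(OC)C(OC)=CC(=O)[C@@]45c4cc(=O)c5c(OCOC)cc(OC)cc5o4)O2 | intermediate
36 | 7α,9α-diol with C8=C17 exocyclic alkene | C=C1[C@H](O)C[C@H]2C(C)(C)C[C@H](O[Si](C)(C)C(C)(C)C)C[C@]2(C)[C@@]1(O)C[C@@H]1C(C)=CC[C@H]2C(OC)(OC)C(OC)=CC(=O)[C@@]12c1cc(=O)c2c(OCOC)cc(OC)cc2o1 | intermediate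
37 | 7-ketone: 2-O-TBS, 5-O-MOM, C5′ dimethyl ketal derivative of the target | C=C1C(=O)C[C@H]2C(C)(C)C[C@H](O[Si](C)(C)C(C)(C)C)C[C@]2(C)[C@@]1(O)C[C@@H]1C(C)=CC[C@H]2C(OC)(OC)C(OC)=CC(=O)[C@@]12c1cc(=O)c2c(OCOC)cc(OC)cc2o1 | intermediate
38 | dichrostachine N | C=C1C(=O)C[C@H]2C(C)(C)C[C@H](O)C[C@]2(C)[C@@]1(O)C[C@@H]1C(C)=CC[C@H]2C(=O)C(OC)=CC(=O)[C@@]12c1cc(=O)c2c(O)cc(OC)cc2o1 | target

## Step count and least certain steps

Total: 24 steps. Longest linear sequence: 17 steps (steps 1–11 and 19–24, from 1). The second branch is steps 12–14 and 16–18 from 20, with step 15 as a one-step side branch.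

**Step 6 (key step).** Intermolecular metathesis at the exposed allyl group, or ruthenium-hydride-induced migration of the allyl double bond followed by ring contraction, could compete if closure onto the neopentyl vinyl group is slow. The fallback makes the same C2–C3 bond by reductive carbonyl coupling. It sets out from 10: ozonolysis (O3; Me2S) of both terminal alkenes gives the keto dialdehyde F1. SmI2 in THF at −78 °C effects intramolecular pinacol coupling of the 1,6-dialdehyde to the cis-2,3-diol F2, which the hindered ketone should survive. Thiocarbonyldiimidazole then gives the cyclic thionocarbonate F3, and Corey–Winter olefination with P(OMe)3 returns to the route at 11.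

**Step 14.** The ester tether must reach its less stable conformation and the diene is (Z), so the heat required may allow 1,5-hydrogen shift or geometric isomerisation of the diene, or polymerisation of the dienone, before cycloaddition. The fallback raises the dienophile to the quinone level. It sets out from 23: PhI(OAc)2 in aqueous MeCN gives the quinone ester F4, which should cyclise at or below room temperature to the ene-dione lactone F5 by the same tether-enforced geometry. Ketalisation with HC(OMe)3 and camphorsulfonic acid in MeOH takes place at the C5′ ketone only (C2′ is a hindered vinylogous ester) and returns to the route at 25.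

**Step 16.** Addition to a carbonyl on quaternary C1′ may be slow. The liberated alkoxide may cleave the non-enolisable 1,3-dicarbonyl array by retro-Claisen reaction, and the C11 hydroxyl may close onto the diketone in competition with the phenol. The fallback sets out from 25: Me2AlN(OMe)Me opens the lactone to the hydroxy Weinreb amide F6, and Et3SiCl gives the silyl ether F7. The dianion of 27 acylates on the amide through a chelated tetrahedral intermediate that cannot fragment, giving the β-diketone silyl ether F8. PPTS in toluene followed by buffered HF·pyridine closes the pyranone, removes the silyl group and returns at 29.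

**Step 19.** Transmetalation and reductive elimination at the tetrasubstituted C9 centre beside quaternary C10 may be slow enough for β-hydride elimination or protonolysis of the alkylzinc to take over. The fallback changes the nucleophile to boron and sets out from 31: CuI/PPh3-catalysed borylation with B2pin2 and LiOMe gives the pinacol boronate F9, and KHF2 converts it into the potassium trifluoroborate F10. Suzuki–Miyaura coupling of F10 with 19 (Pd(OAc)2, RuPhos, Cs2CO3, toluene–H2O, 80 °C) returns at 33.

**Step 22.** Deprotonation at C11 (opening towards the Δ9(11) 8-ol), Lewis-acid-induced semipinacol shift of the epoxy alcohol, or attack of the aluminium amide on the chromone or the vinylogous ester may compete with removal of a C17 hydrogen. The fallback moves the oxygen by a radical transposition and then uses a trisubstituted epoxide, whose opening is regiochemically unambiguous. It sets out from 35: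
- thiocarbonyldiimidazole gives the C7 thiocarbonyl imidazolide F11;
- Bu3SnH/AIBN at high stannane concentration generates the C7 radical, which opens the epoxide at C8–O, and the C9 alkoxy radical is reduced to the transposed allylic alcohol F12 (C7=C8, 9α-OH);
- VO(acac)2/t-BuOOH, now directed by the 9α-hydroxyl, gives the 7α,8α-epoxide F13;
- Cp2TiCl (trivalent titanium, from Cp2TiCl2 and Mn) cleaves the tertiary C8–O bond homolytically and the radical loses a C17 hydrogen, which returns at 36.

## Further compounds

F1 | step 6 | 5-(tert-butyldimethylsilyloxy)-2-methyl-3-(2-methyl-1-oxopropan-2-yl)-2-(2-oxoethyl)cyclohexanone, configuration as in 10 | C1[C@H](O[Si](C)(C)C(C)(C)C)C[C@@H](C(C)(C)C=O)[C@](C)(CC=O)C1=O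
F2 | step 6 | 7α-(tert-butyldimethylsilyloxy)-2,3-cis-dihydroxy-4,4,10β-trimethyl-5α-decalin-9-one | C1[C@H](O[Si](C)(C)C(C)(C)C)C[C@H]2C(C)(C)C(O)C(O)C[C@]2(C)C1=O
F3 | step 6 | 2,3-cyclic thionocarbonate of F2 | C1[C@H](O[Si](C)(C)C(C)(C)C)C[C@H]2C(C)(C)C3OC(=S)OC3C[C@]2(C)C1=O
F4 | step 14 | (Z)-3-methylpenta-2,4-dienyl 4-methoxy-3,6-dioxocyclohexa-1,4-diene-1-carboxylate | C=C/C(C)=C\COC(=O)C1=CC(=O)C(OC)=CC1=O
F5 | step 14 | ene-dione lactone: 25 with a C5′ ketone in place of the ketal (racemic) | O=C1OC[C@@H]2C(C)=CC[C@H]3C(=O)C(OC)=CC(=O)[C@@]123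
F6 | step 16 | hydroxy Weinreb amide from 25 (N-methoxy-N-methylcarboxamide on C1′, C11 hydroxymethyl on C12) | OC[C@@H]1C(C)=CC[C@H]2C(OC)(OC)C(OC)=CC(=O)[C@@]12C(=O)N(C)OC
F7 | step 16 | C11 triethylsilyl ether of F6 | CC[Si](CC)(CC)OC[C@@H]1C(C)=CC[C@H]2C(OC)(OC)C(OC)=CC(=O)[C@@]12C(=O)N(C)OC
F8 | step 16 | C11 triethylsilyl ether of β-diketone 28 | CC[Si](CC)(CC)OC[C@@H]1C(C)=CC[C@H]2C(OC)(OC)C(OC)=CC(=O)[C@@]12C(=O)CC(=O)c1c(O)cc(OC)cc1OCOC
F9 | step 19 | C11 pinacol boronate corresponding to 31 | CC1(C)OB(C[C@@H]2C(C)=CC[C@H]3C(OC)(OC)C(OC)=CC(=O)[C@@]23c2cc(=O)c3c(OCOC)cc(OC)cc3o2)OC1(C)C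
F10 | step 19 | potassium C11 trifluoroborate corresponding to 31 | [K+].F[B-](F)(F)C[C@@H]1C(C)=CC[C@H]2C(OC)(OC)C(OC)=CC(=O)[C@@]12c1cc(=O)c2c(OCOC)cc(OC)cc2o1
F11 | step 22 | 7-O-(imidazol-1-ylthiocarbonyl) derivative of 35 | C[C@@]12[C@H](OC(=S)n6ccnc6)C[C@H]3C(C)(C)C[C@H](O[Si](C)(C)C(C)(C)C)C[C@]3(C)[C@]1(C[C@@H]4C(C)=CC[C@H]5C(OC)(OC)C(OC)=CC(=O)[C@@]45c4cc(=O)c5c(OCOC)cc(OC)cc5o4)O2
F12 | step 22 | transposed allylic alcohol: C7=C8 alkene with 8-methyl, 9α-hydroxyl | CC1=CC[C@H]2C(C)(C)C[C@H](O[Si](C)(C)C(C)(C)C)C[C@]2(C)[C@@]1(O)C[C@@H]1C(C)=CC[C@H]2C(OC)(OC)C(OC)=CC(=O)[C@@]12c1cc(=O)c2c(OCOC)cc(OC)cc2o1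
F13 | step 22 | 7α,8α-epoxide of F12 (9α-hydroxyl) | C[C@@]12O[C@@H]1C[C@H]3C(C)(C)C[C@H](O[Si](C)(C)C(C)(C)C)C[C@]3(C)[C@@]2(O)C[C@@H]4C(C)=CC[C@H]5C(OC)(OC)C(OC)=CC(=O)[C@@]45c4cc(=O)c5c(OCOC)cc(OC)cc5o4
A1 | alternative 1 | ring C acid with quaternary C1′ (C2′ carboxylic acid, C5′ dimethyl acetal, C11 PMB ether) | COc1ccc(COC[C@@H]2C(C)=CC[C@@H](C(OC)OC)[C@]2(C(=O)O)c2cc(=O)c3c(O)cc(OC)cc3o2)cc1
A2 | alternative 1 | δ-lactone (C2′, O, C14, C15, C6′, C1′) with chromonyl on C1′ (either epimer), dimethoxymethyl on C6′ and (Z)-4-(4-methoxybenzyloxy)but-2-en-2-yl on C14 | O=C1O[C@H](/C(C)=C\COCc2ccc(OC)cc2)C[C@@H](C(OC)OC)C1c1cc(=O)c2c(O)cc(OC)cc2o1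
A3 | alternative 2 | 2α-silyloxy-7-oxo-trans-decalin with 8α-methyl and 9β-CH2OPMB | C[C@@H]1C(=O)C[C@H]2C(C)(C)C[C@H](O[Si](C)(C)C(C)(C)C)C[C@]2(C)[C@H]1COCc1ccc(OC)cc1
A4 | alternative 2 | acyclic trienone precursor (isopropenyl, C5=C10 alkene, C8=C9 enone, C2 silyl ether, C11 PMB ether) | C=C(C)C[C@H](O[Si](C)(C)C(C)(C)C)C/C(C)=C/CC(=O)/C(C)=C/COCc1ccc(OC)cc1
A5 | alternative 3 | protected target with ring D complete (2α- and 7α-OTBS, 5-OMOM) | C=C1[C@H](O[Si](C)(C)C(C)(C)C)C[C@H]2C(C)(C)C[C@H](O[Si](C)(C)C(C)(C)C)C[C@]2(C)[C@@]1(O)C[C@@H]1C(C)=CC[C@H]2C(=O)C(OC)=CC(=O)[C@@]12c1cc(=O)c2c(OCOC)cc(OC)cc2o1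
A6 | alternative 3 | cis-fused γ-lactone (C5′ carbonyl, C2′ bearing phenylsulfonyl, either C2′ epimer) on ring C of the coupled skeleton | C=C1[C@H](O[Si](C)(C)C(C)(C)C)C[C@H]2C(C)(C)C[C@H](O[Si](C)(C)C(C)(C)C)C[C@]2(C)[C@@]1(O)C[C@@H]1C(C)=CC[C@H]2C(=O)OC(S(=O)(=O)c3ccccc3)[C@@]12c1cc(=O)c2c(OCOC)cc(OC)cc2o1
A7 | alternative 3 | 1-methoxyvinyl phenyl sulfone | C=C(OC)S(=O)(=O)c1ccccc1
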